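A product that is lost as it forms can mislead: carry its last rise forward and it overshoots once the loss catches up with the making.

in all of them: L 2.6 mM (held)
- eta: X 0.050 M; the very flask that is asked about, followed so far
- theta: X 0.075 M; run made earlier
- flask: X 0.050 M; time 25 min

- eta (time / min: J / %, X / %): 1.33: 5.1, 94.6; 2.50: 9.8, 90.2; 4.00: 15.0, 83.1; 5.00: 19.1, 79.1
- theta (time / min: J / %, X / %): 2.00: 7.1, 92.5; 6.00: 20.1, 77.7; 12.0: 32.2, 58.0; 20.0: 40.0, 38.0

(readings scatter by 0.3 percentage points)

1. the J standing at 25 min, as a percentage of the X charged
2. concentration of G in solution at 25 min, in percent of saturation

- at the start none of L is in solution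
- G is what L becomes in solution

I reckoned in two ways when J stopped rising. The first used J's readings in the theta run and nothing else. J rose by these fractions of the charge per minute:

6.00 min to 12.0 min: 0.0202 /min

12.0 min to 20.0 min: 0.00975 /min

Carrying that falling slope down to zero gave 22.6 min. This is the crossing time, my reading from theta of the moment at which J is made as fast as it is lost.

The second way used other evidence: the late decay of X in theta, a pseudo-first-order constant, and the shrinking of X + J per unit of J standing.

k = 0.0529 /min, k' = 0.0422 /min

ln(k/k')/(k − k') = 21.1 min

The second way came out earlier than the first, and it was the one that cheated: it holds k from the start, yet early theta lost X at 0.0390 /min, slower than k. I kept 22.6 min. The asked time lies past it and theta's last reading before it, the two 5.00 min apart, and J had risen faster per minute in eta by 5.00 min than in theta by 6.00 min, so I expected J a little above theta's 40.0 %.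

The forecast, higher than that reading, gave 43 % (39 % to 46 %) and 87 % of saturation (65 % to 97 %), noting “J is being lost onward”.

The flask gave 42.4 % of J, with G at 91.4 % of saturation, both inside those ranges.

    X + G → J (k = 25.0 /M/min)
    L ⇌ G, rate k2*(csat - [G]) (kL = 3.50 /min)
    J ⇌ Z (K = 8.20, k = 0.0430 /min)

At 25.0 min, past my crossing time, the flask made J at 0.934 of the rate at which it used J up, each taken net, so J was already falling slowly. In the flask left until 1.5 h, later than the crossing, J had fallen to 15.0 %.

The earlier runs and the new flask are simulated with constants of no real substance; the scatter is artificial.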